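**Plan**

- Retrosynthesis (clerodane numbering): the butenolide is cut at C12–C13 (alkenyl–bromofuranone coupling), C18 at C4 (enol triflate/cuprate), and the 6-OAc/7,8-diol array goes back to a Δ7-6-enone. Ring B is then cut at C5–C10 and C8–C9, which opens ring A as well, and the chain is cut at C4–C5 (aldol).
- Enabling feature: ring B (C5–C10) has oxygen at C6, a quaternary C5 (methyl) trans to H-10, and a quaternary C9 next to C10. It therefore maps onto a 2-silyloxydiene C5=C6–C7=C8 and an (E)-2-methyl enal C9=C10 (C11 = CHO) joined by the four ring-A atoms C1–C4.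
- Forward: a lactol Wittig reaction and oxidation give an enoate aldehyde; a boron aldol with (E)-hex-4-en-3-one joins C4–C5; bis-silylation gives the dienol ether; the ester becomes the enal; one intramolecular Diels–Alder reaction closes ring B and ring A together. Ring B is then oxidised, ring A receives its methyl alkene, and the side chain is coupled last.
- Stereochemistry: C4 (temporary, R) comes from the reagent-controlled aldol. C5, C9 and C10 (and temporary C8) come from the cycloaddition under matched control by C4 and a chiral oxazaborolidinium. C6 comes from a Luche reduction anti to C19, and C7/C8 from β-face osmylation.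
- Spectator groups: C4 is carried as a silyl-protected carbinol, which the aldol delivers directly, which fixes the diene face, and which is less prone to ionise next to the dienol ether than an acetal. C11 is an ester until the dienol ether exists and an alkyne after the cycloaddition.

Key step: step 7

Remark on the chemistry (assumption): clerodane numbering is used for all intermediates, α is the face of the C5 methyl group (C19) and β that of H-10; the (−)-Ipc2BOTf aldol is assumed to follow its usual sense with ethyl ketones (attack on the aldehyde Si face); 1, 2, 5 and 24 are taken as commercial.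

**Route**

Step 1
Reactants: 1 tetrahydro-2H-pyran-2-ol; 2 ethyl 2-(triphenyl-λ5-phosphanylidene)propanoate
Product: 3 ethyl (E)-7-hydroxy-2-methylhept-2-enoate
Conditions: toluene, 80 °C
Reagents that add atoms: none
Why: Wittig olefination of the ring-opened hydroxy aldehyde with the stabilised α-methyl ylide should give the (E)-trisubstituted enoate, the masked C9=C10 dienophile with C11 at the ester level, and sets no stereocentre.

Step 2
Reactants: 3 ethyl (E)-7-hydroxy-2-methylhept-2-enoate
Product: 4 ethyl (E)-2-methyl-7-oxohept-2-enoate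
Conditions: TEMPO (10 mol%), PhI(OAc)2, CH2Cl2, 25 °C
Reagents that add atoms: none
Why: Oxoammonium (TEMPO) oxidation should stop at the aldehyde and leave the conjugated ester untouched, which gives the C4 electrophile for the aldol.

Step 3
Reactants: 5 (E)-hex-4-en-3-one; 4 ethyl (E)-2-methyl-7-oxohept-2-enoate
Product: 8 ethyl (2E,7R,8S,10E)-7-hydroxy-2,8-dimethyl-9-oxododeca-2,10-dienoate, via Z-enol diisopinocampheylborinate 6 (not isolated), via boron aldolate 7 (not isolated)
Conditions: (−)-Ipc2BOTf [(−)-diisopinocampheylboron triflate, from (+)-α-pinene], i-Pr2NEt, CH2Cl2, −78 °C; then 4, −78 → −20 °C; H2O2, MeOH, pH 7 buffer, 0 °C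
Reagents that add atoms: none
Why: Reagent-controlled boron aldol, in which the amine and boron triflate enolise the ethyl ketone at its only α-CH2 to the (Z)-enol borinate, the chair transition state gives the syn aldol, and the isopinocampheyl ligands direct attack to the aldehyde Si face, which sets C4 (7R in chain numbering) while the boron enolate leaves the enoate alone.

Step 4
Reactants: 8 ethyl (2E,7R,8S,10E)-7-hydroxy-2,8-dimethyl-9-oxododeca-2,10-dienoate
Product: 10 ethyl (2E,7R,8Z,10E)-7,9-bis[(tert-butyldimethylsilyl)oxy]-2,8-dimethyldodeca-2,8,10-trienoate, via mono-silyl ether 9 (not isolated)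
Conditions: TBSOTf (2.6 equiv), Et3N (4 equiv), CH2Cl2, −78 → 0 °C
Reagents that add atoms: tert-butyldimethylsilyl triflate, CC(C)(C)[Si](C)(C)OS(=O)(=O)C(F)(F)F
Why: Soft enolisation with silyl triflate and amine, in which the carbinol is silylated first and O-silylation of the ketone with loss of the C5 proton (the only α′ hydrogen) should give the cross-conjugated 2-silyloxydiene, with the bulkier C4 branch cis to the silyloxy group (8Z, tether outside and methyl inside) to avoid allylic strain with the propenyl group, the C5 stereocentre disappearing and no free enolate being formed that could add to the enoate.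

Step 5
Reactants: 10 ethyl (2E,7R,8Z,10E)-7,9-bis[(tert-butyldimethylsilyl)oxy]-2,8-dimethyldodeca-2,8,10-trienoate
Product: 11 (2E,7R,8Z,10E)-7,9-bis[(tert-butyldimethylsilyl)oxy]-2,8-dimethyldodeca-2,8,10-trien-1-ol
Conditions: i-Bu2AlH (2.5 equiv), CH2Cl2, −78 °C; aq. potassium sodium tartrate
Reagents that add atoms: none
Why: Hydride reduction of the enoate to the allylic alcohol at −78 °C should leave the silyl ether and the dienol ether untouched because no acid, fluoride or protic base is involved.

Step 6
Reactants: 11 (2E,7R,8Z,10E)-7,9-bis[(tert-butyldimethylsilyl)oxy]-2,8-dimethyldodeca-2,8,10-trien-1-ol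
Product: 12 (2E,7R,8Z,10E)-7,9-bis[(tert-butyldimethylsilyl)oxy]-2,8-dimethyldodeca-2,8,10-trienal
Conditions: MnO2, CH2Cl2, 25 °C
Reagents that add atoms: none
Why: MnO2 oxidises only the allylic alcohol and is neutral and heterogeneous, so the (E)-2-methyl enal should form without loss of the acid-labile dienol ether and is taken at once into the cycloaddition.

Step 7
Reactants: 12 (2E,7R,8Z,10E)-7,9-bis[(tert-butyldimethylsilyl)oxy]-2,8-dimethyldodeca-2,8,10-trienal
Product: 13 cycloadduct, a trans-fused Δ6-octalin with 6-OTBS enol ether, 4α-OTBS (4R), 5α-CH3, 8β-CH3, 9α-CH3, 9β-CHO and 10β-H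
Conditions: (R)-3,3-diphenyl-1-(2-methylphenyl)tetrahydro-1H,3H-pyrrolo[1,2-c][1,3,2]oxazaborole (20 mol%), Tf2NH (16 mol%), CH2Cl2 (0.01 M), −78 → −40 °C; Et3N quench
Reagents that add atoms: none
Why: The boron-bound (E)-enal C9=C10 should add across the 2-silyloxydiene C5=C6–C7=C8 in a concerted, strongly asynchronous [4+2] in which the polarity-matched C5–C10 bond (enol ether carbon to enal β-carbon) runs ahead of C8–C9. The closest known reactions are oxazaborolidinium-catalysed Diels–Alder additions of 2-substituted enals to 2-silyloxydienes and Lewis-acid-catalysed type-1 intramolecular Diels–Alder reactions of trienals. Ring B closes by the cycloaddition itself, and ring A closes as the six-membered tether ring C1–C4 through the shared C5–C10 bond in a chair-like arrangement. C9 against C10 follows from the (E)-enal (suprafacial addition keeps C20 cis to C1 and the formyl group cis to H-10), C8 from the (E)-propenyl terminus, and the trans relation of C19 and H-10 from the formyl-endo transition state with the tether on the outside position of C5. The absolute sense is doubly secured: allylic 1,3-strain with the C6 silyloxy group holds H-4 in the diene plane, so C3 leaves on the β face with the C4 silyloxy group anti to the incoming enal, and the (R)-catalyst in its formyl C–H···O bound s-trans complex screens the C9 Re face, leaving open the Si face that the endo, trans-fused mode requires. The step needs endo over exo and catalysed over background reaction, the first secured by Lewis-acid activation together with the matched C4 centre, the second by low temperature and a slight deficit of Tf2NH so that no free acid attacks the dienol ether.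

Step 8
Reactants: 13 cycloadduct
Product: 14 alkyne, as 13 with 9β-ethynyl in place of the formyl group
Conditions: Me3SiCHN2, n-BuLi, THF, −78 → 0 °C
Reagents that add atoms: (trimethylsilyl)diazomethane, C[Si](C)(C)C=[N+]=[N-]
Why: Colvin rearrangement, in which lithiated Me3SiCHN2 adds to the non-enolisable aldehyde and Peterson elimination, loss of N2 and 1,2-hydrogen shift of the alkylidene carbene should give the terminal alkyne under aprotic conditions that keep the silyl enol ether, the alkyne being a C11/C12 handle that survives the later oxidation, hydride, triflation and cuprate steps.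

Step 9
Reactants: 14 alkyne
Product: 15 Δ7-6-enone with 4α-OTBS, 5α-CH3, 8-CH3, 9α-CH3, 9β-ethynyl and 10β-H
Conditions: IBX, 4-methoxypyridine N-oxide, DMSO, 25 → 45 °C
Reagents that add atoms: none
Why: IBX dehydrogenation of the silyl enol ether through an oxygen-bound pentavalent iodine enolate and single-electron transfer should give the Δ7-6-enone, the only possible site because C5 is quaternary, and unlike a palladium enolate route it needs no reagent on the C7 α face under the axial C19 and C20 methyl groups to reach the α-hydrogen at C8, whose stereocentre disappears.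

Step 10
Reactants: 15 Δ7-6-enone
Product: 16 6α-allylic alcohol
Conditions: NaBH4, CeCl3·7H2O, MeOH/THF, −78 → −40 °C
Reagents that add atoms: none
Why: Luche 1,2-reduction, in which hydride should add axially from the β face, anti to the adjacent axial C19 methyl group and away from the peri 4α-silyloxy group, to give the equatorial 6α-alcohol.

Step 11
Reactants: 16 6α-allylic alcohol
Product: 17 6α-acetate
Conditions: Ac2O, DMAP, Et3N, CH2Cl2, 25 → 40 °C
Reagents that add atoms: acetic anhydride, CC(=O)OC(C)=O
Why: DMAP-catalysed acylation of the single free hydroxyl group installs the C6 acetate of the target before the diol exists, so that no selective acylation of a triol is ever needed.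

Step 12
Reactants: 17 6α-acetate
Product: 18 4α-alcohol (6α-OAc, Δ7, 9β-ethynyl)
Conditions: HF·pyridine, pyridine, THF, 0 → 25 °C
Reagents that add atoms: none
Why: Fluoride cleavage of the secondary silyl ether with weakly acidic HF·pyridine should free the C4 carbinol without the base-induced 6→4 acetyl migration that a basic fluoride source could cause.

Step 13
Reactants: 18 4α-alcohol
Product: 19 4-ketone (6α-OAc, Δ7, 9β-ethynyl)
Conditions: Dess–Martin periodinane, NaHCO3, CH2Cl2, 25 °C
Reagents that add atoms: none
Why: Dess–Martin oxidation gives the C4 ketone, which removes the temporary C4 stereocentre and can neither epimerise nor eliminate because C5 is quaternary.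

Step 14
Reactants: 19 4-ketone
Product: 20 7β,8β-diol (8α-CH3, 6α-OAc, 4-ketone, 9β-ethynyl)
Conditions: OsO4 (10 mol%), N-methylmorpholine N-oxide, MeSO2NH2, acetone/H2O (5:1), 25 °C; aq. Na2SO3
Reagents that add atoms: osmium tetroxide, O=[Os](=O)(=O)=O (delivers both oxygen atoms), regenerated by N-methylmorpholine N-oxide, C[N+]1([O-])CCOCC1, and water, O
Why: OsO4 syn-dihydroxylation ([3+2] addition, catalytic in osmium) should take place on the β face of the only alkene, opposite the axial C19 and C20 methyl groups and anti to the allylic acetate, which sets 7β-OH and 8β-OH (8α-methyl) while the alkyne and the ketone are inert.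

Step 15
Reactants: 20 7β,8β-diol
Product: 21 7,8-acetonide
Conditions: Me2C(OMe)2, pyridinium p-toluenesulfonate (cat.), CH2Cl2, 25 °C
Reagents that add atoms: 2,2-dimethoxypropane, COC(C)(C)OC
Why: Acid-catalysed acetalisation of the cis-diol (tertiary axial and secondary equatorial hydroxyl) gives the acetonide that shields both hydroxyl groups from Tf2O, the cuprate and the zirconium hydride.

Step 16
Reactants: 21 7,8-acetonide
Product: 22 Δ3-enol triflate (4-OTf)
Conditions: Tf2O, 2,6-di-tert-butyl-4-methylpyridine, CH2Cl2, 0 → 25 °C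
Reagents that add atoms: triflic anhydride, O=S(=O)(OS(=O)(=O)C(F)(F)F)C(F)(F)F
Why: Enol triflate formation with Tf2O and a hindered pyridine, a protocol without strong base that tolerates acetates, can only engage C3 because C5 is quaternary, which fixes the position of the future Δ3 double bond.

Step 17
Reactants: 22 Δ3-enol triflate
Product: 23 Δ3-4-methyl compound (C18 installed; 6α-OAc, 7,8-acetonide, 9β-ethynyl)
Conditions: Me2CuLi (from MeLi and CuI, 5 equiv), THF, −20 → 0 °C
Reagents that add atoms: lithium dimethylcuprate, [Li+].C[Cu-]C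
Why: Cross-coupling of the enol triflate with lithium dimethylcuprate replaces the triflate by the C18 methyl group without moving the double bond, and acetate and acetonide are inert to the cuprate at low temperature while the excess reagent covers reversible deprotonation of the alkyne.

Step 18
Reactants: 23 Δ3-4-methyl compound; 24 4-bromofuran-2(5H)-one
Product: 26 acetonide of the target, via alkenylzirconocene chloride 25 (not isolated)
Conditions: Cp2Zr(H)Cl, THF, 25 °C; then 24, Pd(PPh3)4 (5 mol%), THF, 25 → 40 °C
Reagents that add atoms: none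
Why: Hydrozirconation adds Zr–H syn across the terminal alkyne with zirconium on the terminal carbon, and the palladium-catalysed Negishi-type coupling of the (E)-alkenylzirconocene with the vinylogous acyl bromide proceeds with retention, so the (E)-C11=C12 bond and the butenolide are installed in one operation after which no strong base or oxidant follows.

Step 19
Reactants: 26 acetonide of the target
Product: 27 CNP0279118.1
Conditions: AcOH/H2O (4:1), 45 °C
Reagents that add atoms: none
Why: Acid-catalysed hydrolysis of the acetonide in aqueous acetic acid frees the 7,8-diol, and the acetate, the butenolide and the trisubstituted alkene tolerate these conditions.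

**Compound list**

1 | tetrahydro-2H-pyran-2-ol (lactol of 5-hydroxypentanal, racemic) | OC1CCCCO1 | starting material
2 | ethyl 2-(triphenyl-λ5-phosphanylidene)propanoate | CCOC(=O)C(C)=P(c1ccccc1)(c1ccccc1)c1ccccc1 | starting material
3 | ethyl (E)-7-hydroxy-2-methylhept-2-enoate | CCOC(=O)/C(C)=C/CCCCO | intermediate
4 | ethyl (E)-2-methyl-7-oxohept-2-enoate | CCOC(=O)/C(C)=C/CCCC=O | intermediate
5 | (E)-hex-4-en-3-one | CCC(=O)/C=C/C | starting material
6 | (Z)-enol diisopinocampheylborinate of 5 | C/C=C(/C=C/C)OB([C@H]1[C@H](C)[C@H]2C[C@@H](C1)C2(C)C)[C@H]1[C@H](C)[C@H]2C[C@@H](C1)C2(C)C | intermediate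
7 | boron aldolate (O-diisopinocampheylboryl derivative of 8) | CCOC(=O)/C(C)=C/CCC[C@@H](OB([C@H]1[C@H](C)[C@H]2C[C@@H](C1)C2(C)C)[C@H]1[C@H](C)[C@H]2C[C@@H](C1)C2(C)C)[C@H](C)C(=O)/C=C/C | intermediate
8 | ethyl (2E,7R,8S,10E)-7-hydroxy-2,8-dimethyl-9-oxododeca-2,10-dienoate | CCOC(=O)/C(C)=C/CCC[C@@H](O)[C@H](C)C(=O)/C=C/C | intermediate
9 | ethyl (2E,7R,8S,10E)-7-[(tert-butyldimethylsilyl)oxy]-2,8-dimethyl-9-oxododeca-2,10-dienoate | CCOC(=O)/C(C)=C/CCC[C@@H](O[Si](C)(C)C(C)(C)C)[C@H](C)C(=O)/C=C/C | intermediate
10 | ethyl (2E,7R,8Z,10E)-7,9-bis[(tert-butyldimethylsilyl)oxy]-2,8-dimethyldodeca-2,8,10-trienoate | CCOC(=O)/C(C)=C/CCC[C@@H](O[Si](C)(C)C(C)(C)C)/C(C)=C(O[Si](C)(C)C(C)(C)C)/C=C/C | intermediate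
11 | (2E,7R,8Z,10E)-7,9-bis[(tert-butyldimethylsilyl)oxy]-2,8-dimethyldodeca-2,8,10-trien-1-ol | OC/C(C)=C/CCC[C@@H](O[Si](C)(C)C(C)(C)C)/C(C)=C(O[Si](C)(C)C(C)(C)C)/C=C/C | intermediate
12 | (2E,7R,8Z,10E)-7,9-bis[(tert-butyldimethylsilyl)oxy]-2,8-dimethyldodeca-2,8,10-trienal (cycloaddition precursor) | O=C/C(C)=C/CCC[C@@H](O[Si](C)(C)C(C)(C)C)/C(C)=C(O[Si](C)(C)C(C)(C)C)/C=C/C | intermediate
13 | cycloadduct: trans-fused Δ6-octalin, 6-OTBS enol ether, 4α-OTBS (4R), 5α-CH3, 8β-CH3, 9α-CH3, 9β-CHO, 10β-H | CC(C)(C)[Si](C)(C)OC1=C[C@H](C)[C@](C)(C=O)[C@H]2CCC[C@@H](O[Si](C)(C)C(C)(C)C)[C@]12C | intermediate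
14 | alkyne: as 13 with 9β-ethynyl in place of CHO | CC(C)(C)[Si](C)(C)OC1=C[C@H](C)[C@](C)(C#C)[C@H]2CCC[C@@H](O[Si](C)(C)C(C)(C)C)[C@]12C | intermediate
15 | Δ7-6-enone: 4α-OTBS, 5α-CH3, 8-CH3, 9α-CH3, 9β-ethynyl, 10β-H | O=C1C=C(C)[C@](C)(C#C)[C@H]2CCC[C@@H](O[Si](C)(C)C(C)(C)C)[C@]12C | intermediate
16 | 6α-allylic alcohol of 15 | O[C@H]1C=C(C)[C@](C)(C#C)[C@H]2CCC[C@@H](O[Si](C)(C)C(C)(C)C)[C@]12C | intermediate
17 | 6α-acetate (4α-OTBS, Δ7, 9β-ethynyl) | CC(=O)O[C@H]1C=C(C)[C@](C)(C#C)[C@H]2CCC[C@@H](O[Si](C)(C)C(C)(C)C)[C@]12C | intermediate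
18 | 4α-alcohol (6α-OAc, Δ7, 9β-ethynyl) | CC(=O)O[C@H]1C=C(C)[C@](C)(C#C)[C@H]2CCC[C@@H](O)[C@]12C | intermediate
19 | 4-ketone (6α-OAc, Δ7, 9β-ethynyl) | CC(=O)O[C@H]1C=C(C)[C@](C)(C#C)[C@H]2CCCC(=O)[C@]12C | intermediate
20 | 7β,8β-diol (8α-CH3, 6α-OAc, 4-ketone, 9β-ethynyl) | CC(=O)O[C@H]1[C@H](O)[C@](C)(O)[C@](C)(C#C)[C@H]2CCCC(=O)[C@]12C | intermediate
21 | 7,8-acetonide of 20 | CC(=O)O[C@H]1[C@@H]2OC(C)(C)O[C@]2(C)[C@](C)(C#C)[C@H]3CCCC(=O)[C@]13C | intermediate
22 | Δ3-enol triflate (4-OTf) of 21 | CC(=O)O[C@H]1[C@@H]2OC(C)(C)O[C@]2(C)[C@](C)(C#C)[C@H]3CCC=C(OS(=O)(=O)C(F)(F)F)[C@]13C | intermediate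
23 | Δ3-4-methyl compound (6α-OAc, 7,8-acetonide, 9β-ethynyl) | CC(=O)O[C@H]1[C@@H]2OC(C)(C)O[C@]2(C)[C@](C)(C#C)[C@H]3CCC=C(C)[C@]13C | intermediate
24 | 4-bromofuran-2(5H)-one | BrC1=CC(=O)OC1 | starting material
25 | (E)-alkenylzirconocene chloride (Cp2ZrCl on C12) | CC(=O)O[C@H]1[C@@H]2OC(C)(C)O[C@]2(C)[C@](C)(/C=C/[Zr](Cl)(C4C=CC=C4)C5C=CC=C5)[C@H]3CCC=C(C)[C@]13C | intermediate
26 | 7,8-acetonide of the target | CC(=O)O[C@H]1[C@@H]2OC(C)(C)O[C@]2(C)[C@](C)(/C=C/C4=CC(=O)OC4)[C@H]3CCC=C(C)[C@]13C | intermediate
27 | CNP0279118.1: 6α-acetoxy-7β,8β-dihydroxycleroda-3,11(E),13-trien-15,16-olide (5α-, 8α-, 9α-methyl, 10β-H) | CC(=O)O[C@H]1[C@H](O)[C@](C)(O)[C@](C)(/C=C/C2=CC(=O)OC2)[C@H]2CCC=C(C)[C@]12C | target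

**Totals**

Total step count: 19. Longest linear sequence: 19 steps (1 → 27).

**Steps most likely to fail**

Step 7 (cycloaddition). What may go wrong: ionisation of the allylic C4 silyloxy group or protodesilylation of the dienol ether by the cationic boron acid before ring closure, or a stepwise Mukaiyama–Michael course that loses the C9/C10 relationship. Fallback (sets out from 10, comes back at 13): the rings are closed without any Lewis acid at the ester oxidation level, with the diene face controlled by the C4 centre alone. Heating 10 in toluene with BHT at 180 °C in a sealed tube should give the ethyl ester congener of the cycloadduct F1, from which diastereomers of the exo mode would have to be separated. Reduction with i-Bu2AlH at −78 °C gives the neopentyl alcohol F2, and oxidation with n-Pr4NRuO4 and N-methylmorpholine N-oxide returns 13.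

Step 4 (dienol ether). What may go wrong: competing deprotonation at the C17 methyl group to give the linear dienol ether, formation of the wrong C5=C6 geometry under equilibrating conditions, or elimination of the C4 silyloxy group. Fallback (sets out from 8, comes back at 10): the amine/silyl triflate enolisation is replaced by irreversible lithium enolate formation on an isolated intermediate. Compound 8 is silylated with TBSOTf and 2,6-lutidine at −78 °C and the mono-silyl ether 9 is isolated. It is then deprotonated with LiN(SiMe3)2 in THF/HMPA at −78 °C in the presence of TBSCl (internal quench), so that kinetic α′-deprotonation and lithium chelation by the C4 oxygen decide regiochemistry and geometry; no new compound arises.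

Step 9 (dehydrogenation). What may go wrong: slow or failing loss of the C8 hydrogen, which is the only one available and sits pseudo-equatorial on the hindered α face, or competing cleavage of the enol ether to the saturated ketone. Fallback (sets out from 13, comes back at 15): the double bond is introduced through the 6,7-dione instead of by dehydrogenation. Rubottom oxidation of 13 (dimethyldioxirane, acetone, −40 °C, then citric acid in MeOH) gives the 7-hydroxy-6-ketone F3. Dess–Martin oxidation followed by Et3N gives the diosphenol F4, enolised towards C8 so that the C8 configuration no longer matters. PhNTf2 and Et3N give the diosphenol triflate F5, and reduction with Pd(OAc)2, PPh3, HCO2H and n-Bu3N in DMF at 60 °C gives the Δ7-6-enone aldehyde F6. The Colvin conditions of step 8, applied to F6 at −78 °C, then give 15.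

**Further compounds**

F1 | step 7 | ethyl ester congener of 13 (CO2Et in place of CHO at C9) | CC(C)(C)[Si](C)(C)OC1=C[C@H](C)[C@](C)(C(=O)OCC)[C@H]2CCC[C@@H](O[Si](C)(C)C(C)(C)C)[C@]12C
F2 | step 7 | neopentyl alcohol (CH2OH in place of CHO at C9 of 13) | CC(C)(C)[Si](C)(C)OC1=C[C@H](C)[C@](C)(CO)[C@H]2CCC[C@@H](O[Si](C)(C)C(C)(C)C)[C@]12C
F0 | step 4 | none | none
F3 | step 9 | 7β-hydroxy-6-ketone (4α-OTBS, 8β-CH3, 9β-CHO) | O=C1[C@H](O)[C@H](C)[C@](C)(C=O)[C@H]2CCC[C@@H](O[Si](C)(C)C(C)(C)C)[C@]12C
F4 | step 9 | diosphenol (7-hydroxy-Δ7-6-enone, 9β-CHO) | O=C1C(O)=C(C)[C@](C)(C=O)[C@H]2CCC[C@@H](O[Si](C)(C)C(C)(C)C)[C@]12C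
F5 | step 9 | diosphenol triflate (7-OTf-Δ7-6-enone, 9β-CHO) | O=C1C(OS(=O)(=O)C(F)(F)F)=C(C)[C@](C)(C=O)[C@H]2CCC[C@@H](O[Si](C)(C)C(C)(C)C)[C@]12C
F6 | step 9 | Δ7-6-enone aldehyde (4α-OTBS, 9β-CHO) | O=C1C=C(C)[C@](C)(C=O)[C@H]2CCC[C@@H](O[Si](C)(C)C(C)(C)C)[C@]12C
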